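**Strategy**

Ring C is disconnected across O1–C2 and C3–C4. Because O1 and the C4 methylene both sit on ring A (at C8a and C4a) while C2 carries ring B and C3 a cis oxygen, ring C is the formal [4+2] adduct of a ring-A ortho-quinone methide and a Z-configured two-carbon unit. One chiral-acid-catalysed cycloaddition of a Z-styrylboronate therefore closes ring C, forms both bonds and sets C2 and C3 cis, boron standing in for the C3 oxygen. The precursor is a ring-A 2-hydroxybenzyl alcohol already carrying the O7 gallate and an O5 benzyl ether; the ring-B and gallate phenols are benzyl ethers too, so boron oxidation and one hydrogenolysis finish the synthesis.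

Key step: step 6

Assumption: 3,4,5-tris(benzyloxy)benzoic acid and 3,4,5-tris(benzyloxy)benzaldehyde are taken as purchasable (each is otherwise reached from methyl gallate by routine benzylation and ester adjustment), and the acid catalyst of step 6 is used as whichever enantiomer delivers the drawn adduct.

Remark: the cycloadduct is labelled (2S,3R) only because boron ranks below carbon in the CIP rules; spatially it matches the (2R,3R) target, and the C–B to C–O exchange proceeds with retention.

**Route**

Step 1
Reactants: 1 3,4,5-tris(benzyloxy)benzoic acid; 2 2,4,6-trihydroxybenzaldehyde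
Product: 4 4-formyl-3,5-dihydroxyphenyl 3,4,5-tris(benzyloxy)benzoate, via acid chloride 3 (not isolated)
Conditions: (COCl)2, DMF (cat.), CH2Cl2, 0 °C to rt, then evaporation; 2 (1.2 equiv), iPr2NEt (1.1 equiv), THF, −30 to 0 °C, slow addition of 3
Reagents that add atoms: none
Why: Acid chloride formation followed by O-acylation of a phenol, which should occur at the para hydroxyl because one equivalent of hindered amine ionises only this most acidic, vinylogous-acid OH while both ortho hydroxyls are hydrogen-bonded to and flanked by the formyl group, and the slight excess of cheap 2 disfavours double acylation.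

Step 2
Reactants: 4 4-formyl-3,5-dihydroxyphenyl 3,4,5-tris(benzyloxy)benzoate
Product: 5 3-(benzyloxy)-4-formyl-5-hydroxyphenyl 3,4,5-tris(benzyloxy)benzoate
Conditions: BnOH (1.05 equiv), PPh3, DIAD, THF, 0 °C to rt
Reagents that add atoms: benzyl alcohol, OCc1ccccc1
Why: Mitsunobu etherification of one of two equivalent ortho hydroxyls, which should stop at the mono-ether because the remaining OH is then locked in the chelate with the formyl oxygen, and whose neutral conditions leave the aryl ester untouched.

Step 3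
Reactants: 5 3-(benzyloxy)-4-formyl-5-hydroxyphenyl 3,4,5-tris(benzyloxy)benzoate
Product: 6 3-(benzyloxy)-5-hydroxy-4-(hydroxymethyl)phenyl 3,4,5-tris(benzyloxy)benzoate
Conditions: NaBH4, THF/H2O (20:1), 0 °C, short reaction time; pH 7 phosphate buffer; filtration through Et3N-washed silica, used at once
Reagents that add atoms: none
Why: Borohydride reduction of the aldehyde is fast at 0 °C and should spare the electron-rich aryl trialkoxybenzoate in the absence of alkoxide, while the neutral work-up and immediate use guard the acid-labile, electron-rich 2-hydroxybenzyl alcohol against premature loss of water.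

Step 4
Reactants: 7 3,4,5-tris(benzyloxy)benzaldehyde
Product: 8 1,2,3-tris(benzyloxy)-5-ethynylbenzene
Conditions: dimethyl (1-diazo-2-oxopropyl)phosphonate, K2CO3, MeOH/THF, 0 °C to rt
Reagents that add atoms: dimethyl (1-diazo-2-oxopropyl)phosphonate, COP(=O)(OC)C(=[N+]=[N-])C(C)=O
Why: Seyferth–Gilbert homologation in the Ohira–Bestmann variant, in which the diazomethylphosphonate anion released by methanolysis olefinates the non-enolisable aldehyde and the diazoalkene loses N2 with a 1,2-hydrogen shift to give the terminal alkyne, benzyl ethers being inert.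

Step 5
Reactants: 8 1,2,3-tris(benzyloxy)-5-ethynylbenzene; 9 pinacolborane
Product: 10 (Z)-2-[3,4,5-tris(benzyloxy)phenyl]ethenylboronic acid pinacol ester
Conditions: [Rh(cod)Cl]2 (1.5 mol %), P(iPr)3 (6 mol %), Et3N, cyclohexane, rt, alkyne in slight excess
Reagents that add atoms: none
Why: Rhodium-catalysed trans-hydroboration of a terminal arylalkyne through a rhodium vinylidene, with the bulky trialkylphosphine and Et3N suppressing ordinary syn addition, should place boron on the terminal carbon cis to the aryl group and so give the Z-alkenylboronate.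

Step 6
Reactants: 6 3-(benzyloxy)-5-hydroxy-4-(hydroxymethyl)phenyl 3,4,5-tris(benzyloxy)benzoate; 10 (Z)-2-[3,4,5-tris(benzyloxy)phenyl]ethenylboronic acid pinacol ester
Product: 12 (2S,3R)-5-(benzyloxy)-3-(4,4,5,5-tetramethyl-1,3,2-dioxaborolan-2-yl)-2-[3,4,5-tris(benzyloxy)phenyl]-3,4-dihydro-2H-chromen-7-yl 3,4,5-tris(benzyloxy)benzoate, via ortho-quinone methide 11 (not isolated)
Conditions: 3,3'-bis(2,4,6-triisopropylphenyl)-1,1'-binaphthyl-2,2'-diyl N-triflylphosphoramide (10 mol %, the enantiomer that gives 12), 5 Å MS, PhMe, −40 to 0 °C, 10 (2 equiv), slow addition of 6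
Reagents that add atoms: none
Why: Proposed new method: the acid ionises the benzylic C–OH of 6 to the hydrogen-bonded ortho-quinone methide 11 (exocyclic C4 on C4a, carbonyl O1 on C8a), and the alkene of 10 then adds in one asynchronous, suprafacial inverse-demand oxa-Diels–Alder event in which C4 bonds to the boron-bearing carbon (C3) slightly ahead of O1 closing on the benzylic carbon (C2); the closest known reaction type is the chiral phosphoric acid or N-triflylphosphoramide catalysed [4+2] cycloaddition of ortho-quinone methides from 2-hydroxybenzyl alcohols with styrenes and enol ethers, which has not been extended to alkenylboronates or to catalyst control over a methide without a C4 substituent. Ring C is the only ring formed and closes by intermolecular [4+2] annulation of the four-atom O1=C8a–C4a=C4 heterodiene onto the two alkene carbons. C2 and C3 are created together: their cis relation is dictated by the Z geometry of 10, since both new bonds form on the same alkene face, and their absolute configuration is to be set by the chiral phosphoramide anion, which is hydrogen-bonded to O1 and must select one methide face together with one endo or exo placement of the cis aryl and boryl groups within its 2,4,6-triisopropylphenyl pocket. Regioselectivity is secured by ring B, which stabilises developing positive charge at C2 (assisted by hyperconjugation of the adjacent C–B bond), so that C4 attacks the carbon bearing boron. The step also needs chemoselectivity for cycloaddition over self-alkylation at C6 or C8 of ring A, over transfer of the alkenyl group from boron to C4 and over acid-induced Z-to-E isomerisation; this is served by the O7 ester (more electrophilic methide, less nucleophilic ring A), the O5 benzyl ether (a single possible methide), the weakly Lewis acidic pinacol ester, excess 10, low temperature and slow addition of 6.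

Step 7
Reactants: 12 (2S,3R)-5-(benzyloxy)-3-(4,4,5,5-tetramethyl-1,3,2-dioxaborolan-2-yl)-2-[3,4,5-tris(benzyloxy)phenyl]-3,4-dihydro-2H-chromen-7-yl 3,4,5-tris(benzyloxy)benzoate
Product: 13 (2R,3R)-5-(benzyloxy)-3-hydroxy-2-[3,4,5-tris(benzyloxy)phenyl]-3,4-dihydro-2H-chromen-7-yl 3,4,5-tris(benzyloxy)benzoate
Conditions: NaBO3·4H2O, THF/H2O (1:1), 0 °C to rt
Reagents that add atoms: sodium perborate tetrahydrate, [Na+].[Na+].O[B-]1(O)OO[B-](O)(O)OO1.O.O.O.O.O.O
Why: Boronate oxidation, in which hydroperoxide adds to boron and C3 migrates from boron to oxygen with retention so that the cis C2/C3 relation is carried into the 3-ol, the nearly neutral perborate medium being chosen to spare the 7-O aryl ester and to avoid β-elimination of the ring oxygen.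

Step 8
Reactants: 13 (2R,3R)-5-(benzyloxy)-3-hydroxy-2-[3,4,5-tris(benzyloxy)phenyl]-3,4-dihydro-2H-chromen-7-yl 3,4,5-tris(benzyloxy)benzoate
Product: 14 epigallocatechin 7-O-gallate, (2R,3R)-3,5-dihydroxy-2-(3,4,5-trihydroxyphenyl)-3,4-dihydro-2H-chromen-7-yl 3,4,5-trihydroxybenzoate
Conditions: H2 (1 atm), Pd(OH)2/C, THF/MeOH (1:1), rt; filtration under argon
Reagents that add atoms: none
Why: Catalytic hydrogenolysis of all seven benzyl ethers over Pd(OH)2/C, conditions known to leave the O1–C2 bond, aryl gallate esters and both stereocentres of flavan-3-ols intact, with air excluded to protect the pyrogallol units.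

**Compound list**

1 | 3,4,5-tris(benzyloxy)benzoic acid | OC(=O)c1cc(OCc2ccccc2)c(OCc2ccccc2)c(OCc2ccccc2)c1 | starting material
2 | 2,4,6-trihydroxybenzaldehyde | O=Cc1c(O)cc(O)cc1O | starting material
3 | 3,4,5-tris(benzyloxy)benzoyl chloride | ClC(=O)c1cc(OCc2ccccc2)c(OCc2ccccc2)c(OCc2ccccc2)c1 | intermediate
4 | 4-formyl-3,5-dihydroxyphenyl 3,4,5-tris(benzyloxy)benzoate | O=Cc1c(O)cc(OC(=O)c2cc(OCc3ccccc3)c(OCc3ccccc3)c(OCc3ccccc3)c2)cc1O | intermediate
5 | 3-(benzyloxy)-4-formyl-5-hydroxyphenyl 3,4,5-tris(benzyloxy)benzoate | O=Cc1c(O)cc(OC(=O)c2cc(OCc3ccccc3)c(OCc3ccccc3)c(OCc3ccccc3)c2)cc1OCc1ccccc1 | intermediate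
6 | 3-(benzyloxy)-5-hydroxy-4-(hydroxymethyl)phenyl 3,4,5-tris(benzyloxy)benzoate | OCc1c(O)cc(OC(=O)c2cc(OCc3ccccc3)c(OCc3ccccc3)c(OCc3ccccc3)c2)cc1OCc1ccccc1 | intermediate
7 | 3,4,5-tris(benzyloxy)benzaldehyde | O=Cc1cc(OCc2ccccc2)c(OCc2ccccc2)c(OCc2ccccc2)c1 | starting material
8 | 1,2,3-tris(benzyloxy)-5-ethynylbenzene | C#Cc1cc(OCc2ccccc2)c(OCc2ccccc2)c(OCc2ccccc2)c1 | intermediate
9 | pinacolborane (4,4,5,5-tetramethyl-1,3,2-dioxaborolane) | CC1(C)OBOC1(C)C | starting material
10 | (Z)-2-[3,4,5-tris(benzyloxy)phenyl]ethenylboronic acid pinacol ester | CC1(C)OB(/C=C\c2cc(OCc3ccccc3)c(OCc3ccccc3)c(OCc3ccccc3)c2)OC1(C)C | intermediate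
11 | 5-(benzyloxy)-4-methylidene-3-oxocyclohexa-1,5-dien-1-yl 3,4,5-tris(benzyloxy)benzoate (ortho-quinone methide) | C=C1C(=O)C=C(OC(=O)c2cc(OCc3ccccc3)c(OCc3ccccc3)c(OCc3ccccc3)c2)C=C1OCc1ccccc1 | intermediate
12 | (2S,3R)-5-(benzyloxy)-3-(4,4,5,5-tetramethyl-1,3,2-dioxaborolan-2-yl)-2-[3,4,5-tris(benzyloxy)phenyl]-3,4-dihydro-2H-chromen-7-yl 3,4,5-tris(benzyloxy)benzoate (2,3-cis) | O=C(Oc1cc(OCc2ccccc2)c2c(c1)O[C@H](c1cc(OCc3ccccc3)c(OCc3ccccc3)c(OCc3ccccc3)c1)[C@H](B1OC(C)(C)C(C)(C)O1)C2)c1cc(OCc2ccccc2)c(OCc2ccccc2)c(OCc2ccccc2)c1 | intermediate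
13 | (2R,3R)-5-(benzyloxy)-3-hydroxy-2-[3,4,5-tris(benzyloxy)phenyl]-3,4-dihydro-2H-chromen-7-yl 3,4,5-tris(benzyloxy)benzoate (2,3-cis) | O=C(Oc1cc(OCc2ccccc2)c2c(c1)O[C@H](c1cc(OCc3ccccc3)c(OCc3ccccc3)c(OCc3ccccc3)c1)[C@H](O)C2)c1cc(OCc2ccccc2)c(OCc2ccccc2)c(OCc2ccccc2)c1 | intermediate
14 | epigallocatechin 7-O-gallate, (2R,3R) | O=C(Oc1cc(O)c2c(c1)O[C@H](c1cc(O)c(O)c(O)c1)[C@H](O)C2)c1cc(O)c(O)c(O)c1 | target

**Step count and risks**

Total steps: 8. Longest linear sequence: 6 steps (steps 1, 2, 3, 6, 7, 8); the ring-B branch (steps 4, 5) joins at step 6.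

Steps most likely to fail:

1. Step 6. The cycloaddition may suffer from poor facial selectivity on a methide with no C4 substituent, from loss of the cis relation through a stepwise cationic pathway or acid-induced Z-to-E isomerisation, from transfer of the alkenyl group from boron to C4, or from self-alkylation of ring A. The fallback uses known reactions, sets out from 6 and 10 and returns at 13.
 - 10 is converted with KHF2 (MeOH/H2O, rt) into potassium (Z)-trifluoro{2-[3,4,5-tris(benzyloxy)phenyl]ethenyl}borate F1.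
 - BF3·OEt2 (CH2Cl2, −40 °C) unmasks the alkenyldifluoroborane in the presence of 6. In the established 1,4-addition of alkenylboron reagents to ortho-quinone methides, it transfers the alkenyl group with retention of geometry to the methide carbon, giving the open-chain (Z)-cinnamylphenol F2.
 - Silylation (TBSCl, imidazole, DMF) gives the tert-butyldimethylsilyl ether F3.
 - Jacobsen–Katsuki epoxidation of this cis-β-alkylstyrene gives the cis-(2R,3S)-epoxide F4. The catalyst is (S,S)-N,N'-bis(3,5-di-tert-butylsalicylidene)-1,2-cyclohexanediaminomanganese chloride, a salen complex of trivalent manganese, with mCPBA and N-methylmorpholine N-oxide in CH2Cl2 at −78 °C. The catalyst enantiomer is the one expected by analogy with cis-β-methylstyrene.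
 - Desilylation (Bu4NF buffered with AcOH, THF, 0 °C) and then camphorsulfonic acid at low temperature close ring C by 6-endo attack of O1 on the benzylic epoxide carbon with inversion. This converts the cis-epoxide into the 2,3-cis flavan-3-ol 13, and the route resumes at step 8.

2. Step 1. The mono-acylation may go astray through attack at an ortho hydroxyl, double acylation or intermolecular acyl exchange. The fallback fixes the regiochemistry by chelation-controlled protection instead; it sets out from 2 and returns at 5.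
 - MOMCl (2 equiv) and iPr2NEt in CH2Cl2 leave only the chelated hydroxyl free and give 2-hydroxy-4,6-bis(methoxymethoxy)benzaldehyde F5.
 - BnBr, K2CO3 in DMF alkylate that hydroxyl to 2-(benzyloxy)-4,6-bis(methoxymethoxy)benzaldehyde F6.
 - HCl in MeOH removes both acetals to give 2-(benzyloxy)-4,6-dihydroxybenzaldehyde F7, in which only the para hydroxyl is outside the chelate.
 - Acylation with 3 (iPr2NEt, THF, −30 °C) should then give 5 without ambiguity, and the route resumes at step 3.

3. Step 7. The oxidation may be accompanied by perhydrolysis of the 7-O aryl ester by hydroperoxide, or by base-induced β-elimination of the ring oxygen from the boron ate complex, which would open ring C. The fallback sets out from 12 and returns at 13.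
 - KHF2 (MeOH/H2O, rt) converts 12 into the potassium (2S,3R)-flavan-3-yltrifluoroborate F8.
 - KHSO5 (as 2KHSO5·KHSO4·K2SO4) in acetone/H2O at rt oxidises the C3–B bond within minutes under non-basic conditions and with retention, giving 13.

Further compounds
F1 | step 6 | potassium (Z)-trifluoro{2-[3,4,5-tris(benzyloxy)phenyl]ethenyl}borate | [K+].F[B-](F)(F)/C=C\c1cc(OCc2ccccc2)c(OCc2ccccc2)c(OCc2ccccc2)c1
F2 | step 6 | 3-(benzyloxy)-5-hydroxy-4-{(2Z)-3-[3,4,5-tris(benzyloxy)phenyl]prop-2-en-1-yl}phenyl 3,4,5-tris(benzyloxy)benzoate | Oc1cc(OC(=O)c2cc(OCc3ccccc3)c(OCc3ccccc3)c(OCc3ccccc3)c2)cc(OCc2ccccc2)c1C/C=C\c1cc(OCc2ccccc2)c(OCc2ccccc2)c(OCc2ccccc2)c1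
F3 | step 6 | 3-(benzyloxy)-5-[(tert-butyldimethylsilyl)oxy]-4-{(2Z)-3-[3,4,5-tris(benzyloxy)phenyl]prop-2-en-1-yl}phenyl 3,4,5-tris(benzyloxy)benzoate | CC(C)(C)[Si](C)(C)Oc1cc(OC(=O)c2cc(OCc3ccccc3)c(OCc3ccccc3)c(OCc3ccccc3)c2)cc(OCc2ccccc2)c1C/C=C\c1cc(OCc2ccccc2)c(OCc2ccccc2)c(OCc2ccccc2)c1
F4 | step 6 | 3-(benzyloxy)-5-[(tert-butyldimethylsilyl)oxy]-4-({(2R,3S)-3-[3,4,5-tris(benzyloxy)phenyl]oxiran-2-yl}methyl)phenyl 3,4,5-tris(benzyloxy)benzoate | CC(C)(C)[Si](C)(C)Oc1cc(OC(=O)c2cc(OCc3ccccc3)c(OCc3ccccc3)c(OCc3ccccc3)c2)cc(OCc2ccccc2)c1C[C@H]1O[C@H]1c1cc(OCc2ccccc2)c(OCc2ccccc2)c(OCc2ccccc2)c1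
F5 | step 1 | 2-hydroxy-4,6-bis(methoxymethoxy)benzaldehyde | O=Cc1c(O)cc(OCOC)cc1OCOC
F6 | step 1 | 2-(benzyloxy)-4,6-bis(methoxymethoxy)benzaldehyde | O=Cc1c(OCc2ccccc2)cc(OCOC)cc1OCOC
F7 | step 1 | 2-(benzyloxy)-4,6-dihydroxybenzaldehyde | O=Cc1c(OCc2ccccc2)cc(O)cc1O
F8 | step 7 | potassium [(2S,3R)-5-(benzyloxy)-7-{[3,4,5-tris(benzyloxy)benzoyl]oxy}-2-[3,4,5-tris(benzyloxy)phenyl]-3,4-dihydro-2H-chromen-3-yl]trifluoroborate | O=C(Oc1cc(OCc2ccccc2)c2c(c1)O[C@H](c1cc(OCc3ccccc3)c(OCc3ccccc3)c(OCc3ccccc3)c1)[C@H]([B-](F)(F)F)C2)c1cc(OCc2ccccc2)c(OCc2ccccc2)c(OCc2ccccc2)c1.[K+]
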